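**Retrosynthetic overview**
1. Ring D and the C7 spiro centre come last, by oxidative ring contraction of a chroman-3-one: the aryl ether oxygen moves from C8 to C7 of ring A (quinone formation, then intramolecular SN2′ with loss of the C13 hydroxyl).
2. The chroman-3-one comes from a one-carbon ring expansion of a benzofuranone lactone with an α-chloroprenyl carbenoid, which brings in C1–C5 and sets C5 under thermodynamic control.
3. Ring B is closed by phenoxide ortho-hydroxyalkylation (C12–C13); the C18 carbinol comes from methyl addition to a cyclopentanone.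
4. C20 and C15 are set by an amine-catalysed asymmetric Michael addition of 5-hydroxy-3-methylbenzofuranone (from benzoquinone and an acrylate-derived ketene acetal) to a 2-dioxolanyl cyclopentenone.
5. Ring order: A (benzoquinone) → lactone → C (cyclopentenone) → B → pyranone (expansion) → D (contraction).

Locants used in names: C5 is the O-bearing CH that carries the 2-methylprop-1-enyl group; ring A is C7–C12 (C8 and C11 oxygenated); ring B is C7, C12, C13, C14, C15, C20; ring C is C14–C18 (C18 carries CH3 and OH); C20 carries CH3 and C22 (C=O). The target is then 5R,7S,14R,15S,18S,20R.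

The route is written for whichever of the two pseudo-enantiomeric amine catalysts in step 3 gives 11.

**Step 1**
Reactants: 1 methyl acrylate; 2 1,4-benzoquinone
Product: 5 5-hydroxy-3-methyl-1-benzofuran-2(3H)-one (racemic), via ketene silyl acetal 3 (not isolated), via silylated aryl propanoate 4 (not isolated)
Conditions: Et3SiH, RhCl(PPh3)3 (0.5 mol%), PhMe, 60 °C; then 2, CH2Cl2, −78 °C → rt; then TsOH·H2O, PhMe, 80 °C
Reagents that add atoms: none
Why: Rh-catalysed 1,4-hydrosilylation of the acrylate gives the ketene silyl acetal, which adds to the quinone (Mukaiyama–Michael addition) and aromatises, after which acid removes the silyl group and lactonises onto the ortho phenol; C3 is left racemic because it is enolised in step 3.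

**Step 2**
Reactants: 6 cyclopent-2-en-1-one; 7 2-methoxy-1,3-dioxolane
Product: 10 2-(1,3-dioxolan-2-yl)cyclopent-2-en-1-one, via pyridinium silyl enol ether 8 (not isolated), via pyridinium ketone 9 (not isolated)
Conditions: pyridine, Me3SiOTf, CH2Cl2, −78 °C; then 7, −78 → −20 °C; then DBU, rt
Reagents that add atoms: none
Why: Pyridine adds conjugately and Me3SiOTf traps the enolate as 8, the dioxolanylium ion formed from the ortho ester is captured at C2 (Mukaiyama-type), and DBU eliminates pyridine (a Morita–Baylis–Hillman-type α-functionalisation of the enone); no stereocentre is formed.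

**Step 3**
Reactants: 5 5-hydroxy-3-methyl-1-benzofuran-2(3H)-one; 10 2-(1,3-dioxolan-2-yl)cyclopent-2-en-1-one
Product: 11 (3R)-3-[(1S,2S)-2-(1,3-dioxolan-2-yl)-3-oxocyclopentyl]-5-hydroxy-3-methyl-1-benzofuran-2(3H)-one
Conditions: 9-amino-9-deoxy-epi-quinidine or 9-amino-9-deoxy-epi-quinine (20 mol%, pseudo-enantiomer chosen for the C15 configuration), 2-fluorobenzoic acid (40 mol%), PhMe, 40 °C
Reagents that add atoms: none
Why: Asymmetric Michael addition under iminium activation: the primary amine condenses with 10, the quinuclidine deprotonates 5, and the enol adds to C15 on the catalyst-defined face to create C20 (R) and C15 (S) together, while C14 (S) is set by protonation and equilibration of the α-centre to the trans isomer.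

**Step 4**
Reactants: 11 (3R)-3-[(1S,2S)-2-(1,3-dioxolan-2-yl)-3-oxocyclopentyl]-5-hydroxy-3-methyl-1-benzofuran-2(3H)-one
Product: 12 (3R)-3-[(1S,2R,3S)-2-(1,3-dioxolan-2-yl)-3-hydroxy-3-methylcyclopentyl]-5-hydroxy-3-methyl-1-benzofuran-2(3H)-one
Conditions: MeMgBr (3 equiv), CeCl3 (3 equiv), THF, −78 °C
Reagents that add atoms: methylmagnesium bromide, C[Mg]Br
Why: Organocerium 1,2-addition to the ketone (non-basic, so no enolisation or retro-Michael, and faster than attack on the hindered aryl lactone); methyl enters anti to the adjacent dioxolanyl group on C14, placing the C18 hydroxyl cis to C13 (18S).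

**Step 5**
Reactants: 12 (3R)-3-[(1S,2R,3S)-2-(1,3-dioxolan-2-yl)-3-hydroxy-3-methylcyclopentyl]-5-hydroxy-3-methyl-1-benzofuran-2(3H)-one
Product: 14 tetracyclic lactone triol (ring B closed; 14S 15S 18S 20R; C13 epimers), via aldehyde 13 (not isolated)
Conditions: PPTS, acetone–H2O (10:1), 50 °C; then MgBr2·OEt2, Et3N, CH2Cl2, 0 °C → rt
Reagents that add atoms: water, O
Why: Acetal hydrolysis, then magnesium phenoxide-directed ortho-hydroxyalkylation (intramolecular Friedel–Crafts-type phenol–aldehyde addition) closes ring B at C12, the only ortho position the aldehyde can reach; the trans B/C fusion is already fixed by C14/C15, and the new C13 carbinol centre (either epimer) is removed in step 7.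

**Step 6**
Reactants: 14 tetracyclic lactone triol; 15 1-chloro-3-methylbut-2-ene
Product: 18 chroman-3-one (ring O8–C5–C22(=O)–C20 fused to ring A; 5R 14S 15S 18S 20R; C13 epimers), via lithium carbenoid 16 (not isolated), via chloro ketone 17 (not isolated)
Conditions: 15 (1.5 equiv), LiN(iPr)2 (4.7 equiv), THF, −95 → −20 °C; then rt, 1 h
Reagents that add atoms: none
Why: Proposed new method: lithiation of 15 in the presence of the trilithium salt of 14 gives carbenoid 16, which adds through its α-carbon to the strained aryl lactone carbonyl (γ-attack is blocked by the gem-dimethyl group); the adduct collapses with release of the C8 phenoxide, which displaces chloride at C5, a net 1,2-shift of the aryloxy group from C22 to the carbenoid carbon that expands the five-membered lactone to the six-membered 3-oxo ether, and C5 equilibrates under the basic conditions to the equatorial epimer trans to the axial C20 methyl (5R); the closest known reactions are the chloromethyllithium homologation of esters to α-chloro ketones and the carbonyl addition of lithiated allyl chlorides.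

**Step 7**
Reactants: 18 chroman-3-one
Product: 20 CNP0156201.1 (5R 7S 14R 15S 18S 20R), via hydroxy quinone 19 (not isolated)
Conditions: PhI(OAc)2 (1.1 equiv), MeCN–H2O (4:1), 0 °C; then CSA (20 mol%), 40 °C
Reagents that add atoms: water, O
Why: Oxidative ring contraction: hypervalent-iodine oxidation of the p-alkoxyphenol gives the quinone and frees the C5 alcohol (as in chromanol-to-quinone oxidations), which under acid adds to C7 in a 5-exo oxa-Michael addition while the enol expels the C13 hydroxyl (SN2′ addition–elimination), so the ether oxygen ends on C7 and the ring shrinks from six to five; C7 (S) is fixed because the tether on C20 can only reach the face syn to C22.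

**Compound list**
1 | methyl acrylate | C=CC(=O)OC | starting material
2 | 1,4-benzoquinone | O=C1C=CC(=O)C=C1 | starting material
3 | 1-methoxy-1-(triethylsilyloxy)prop-1-ene (E/Z mixture) | CC=C(OC)O[Si](CC)(CC)CC | intermediate
4 | methyl 2-[2-hydroxy-5-(triethylsilyloxy)phenyl]propanoate (racemic) | COC(=O)C(C)c1cc(O[Si](CC)(CC)CC)ccc1O | intermediate
5 | 5-hydroxy-3-methyl-1-benzofuran-2(3H)-one (racemic, C3 enolisable) | CC1C(=O)Oc2ccc(O)cc12 | intermediate
6 | cyclopent-2-en-1-one | O=C1CCC=C1 | starting material
7 | 2-methoxy-1,3-dioxolane | COC1OCCO1 | starting material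
8 | 1-[3-(trimethylsilyloxy)cyclopent-2-en-1-yl]pyridinium triflate (racemic) | C[Si](C)(C)OC1=CC(CC1)[n+]1ccccc1.[O-]S(=O)(=O)C(F)(F)F | intermediate
9 | 1-[2-(1,3-dioxolan-2-yl)-3-oxocyclopentyl]pyridinium triflate (racemic) | O=C1CCC(C1C1OCCO1)[n+]1ccccc1.[O-]S(=O)(=O)C(F)(F)F | intermediate
10 | 2-(1,3-dioxolan-2-yl)cyclopent-2-en-1-one | O=C1CCC=C1C1OCCO1 | intermediate
11 | (3R)-3-[(1S,2S)-2-(1,3-dioxolan-2-yl)-3-oxocyclopentyl]-5-hydroxy-3-methyl-1-benzofuran-2(3H)-one | O1CCOC1[C@@H]2[C@H](CCC2=O)[C@@]3(C)C(=O)Oc4ccc(O)cc34 | intermediate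
12 | (3R)-3-[(1S,2R,3S)-2-(1,3-dioxolan-2-yl)-3-hydroxy-3-methylcyclopentyl]-5-hydroxy-3-methyl-1-benzofuran-2(3H)-one | O1CCOC1[C@@H]2[C@H](CC[C@]2(C)O)[C@@]3(C)C(=O)Oc4ccc(O)cc34 | intermediate
13 | (1R,2S,5S)-2-hydroxy-5-[(3R)-5-hydroxy-3-methyl-2-oxo-2,3-dihydro-1-benzofuran-3-yl]-2-methylcyclopentane-1-carbaldehyde | O=C[C@@H]1[C@H](CC[C@]1(C)O)[C@@]2(C)C(=O)Oc3ccc(O)cc23 | intermediate
14 | tetracyclic lactone triol: rings A, B, C plus the lactone O8–C22(=O)–C20; OH on C11, C13 (both epimers) and C18; 14S,15S,18S,20R | O=C1Oc2ccc(O)c3C(O)[C@@H]4[C@H](CC[C@]4(C)O)[C@]1(C)c23 | intermediate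
15 | 1-chloro-3-methylbut-2-ene (prenyl chloride) | CC(C)=CCCl | starting material
16 | (1-chloro-3-methylbut-2-en-1-yl)lithium | [Li]C(Cl)C=C(C)C | intermediate
17 | ring-opened α-chloro ketone: C8–OH free, C20–C22(=O)–C5HCl–CH=C(CH3)2 (C5 and C13 epimers); 14S,15S,18S,20R | CC(C)=CC(Cl)C(=O)[C@@]1(C)c2c(O)ccc(O)c2C(O)[C@@H]2[C@@H]1CC[C@]2(C)O | intermediate
18 | chroman-3-one: six-membered ring O8–C5–C22(=O)–C20 fused to ring A at C7–C8, 2-methylprop-1-enyl on C5, OH on C11, C13 (both epimers) and C18; 5R,14S,15S,18S,20R | CC(C)=C[C@H]1Oc2ccc(O)c3C(O)[C@@H]4[C@H](CC[C@]4(C)O)[C@@](C)(C1=O)c23 | intermediate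
19 | ring-opened hydroxy quinone: ring A as C8,C11-quinone, free C5–OH α-hydroxy ketone on C20, OH on C13 (both epimers) and C18; 5R,14S,15S,18S,20R | CC(C)=C[C@@H](O)C(=O)[C@@]1(C)C2=C(C(=O)C=CC2=O)C(O)[C@@H]2[C@@H]1CC[C@]2(C)O | intermediate
20 | CNP0156201.1; 5R,7S,14R,15S,18S,20R | CC(C)=C[C@H]1O[C@@]23C(=O)C=CC(=O)C2=C[C@@H]2[C@H](CC[C@]2(C)O)[C@@]3(C)C1=O | target

**Step count and weak points**
Total steps: 7. Longest linear sequence: 6 (steps 1, 3, 4, 5, 6, 7).

Step 3 (Michael addition to an α-branched enone; both reactivity and the C20/C15 ratio are uncertain). The fallback sets out from 5 and returns at 11. Silylation of 5 (Me3SiOTf, Et3N) gives 3-methyl-2,5-bis(trimethylsilyloxy)-1-benzofuran F1. Mukaiyama–Michael addition of F1 to cyclopent-2-en-1-one 6 under a chiral o-tolyl oxazaborolidinium triflimide, a catalyst type established for silyl ketene acetals and cyclic enones, gives the regiodefined silyl enol ether (3R)-3-methyl-5-(trimethylsilyloxy)-3-[(1S)-3-(trimethylsilyloxy)cyclopent-2-en-1-yl]-1-benzofuran-2(3H)-one F2. A Me3SiOTf-promoted Mukaiyama reaction of F2 with 2-methoxy-1,3-dioxolane 7 places the dioxolanyl group trans on C14, and aqueous work-up cleaves the aryl silyl ether to give 11.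

Step 6 (the proposed new ring expansion; the carbenoid may decompose, add twice, or attack through its γ-carbon). The fallback uses known chemistry, sets out from 14 and returns at 18. The trilithium salt of 14 (LiN(SiMe3)2) is treated with ClCH2Li, made in the flask from ICH2Cl and MeLi·LiBr at −78 °C; this is the established homologation of esters to chloromethyl ketones and gives the chloromethyl ketone F3. On warming, the C8 phenoxide displaces chloride to give the C5-unsubstituted chroman-3-one F4. Pd-catalysed ketone α-alkenylation of F4 (Pd2(dba)3, tBu3P, LiN(SiMe3)2, 1-bromo-2-methylprop-1-ene, THF) then installs the 2-methylprop-1-enyl group at C5, the only enolisable position, and gives 18 after equilibration of C5.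

Step 7 (the cascade may stop at the open hydroxy quinone or at the aldol stage, or the hydroxyalkyl quinone may isomerise). The fallback sets out from 19, isolated after the PhI(OAc)2 oxidation, and returns at 20. CSA in CH2Cl2 at rt closes the oxa-Michael adduct, the spiro-ether aldol F5 (C12–H, C13–OH). MsCl and Et3N at 0 °C convert the secondary C13 hydroxyl, not the tertiary C18 hydroxyl, into the mesylate F6, which undergoes E1cB elimination in the same flask to give 20.

**Further compounds**
F1 | step 3 | 3-methyl-2,5-bis(trimethylsilyloxy)-1-benzofuran | Cc1c(O[Si](C)(C)C)oc2ccc(O[Si](C)(C)C)cc12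
F2 | step 3 | (3R)-3-methyl-5-(trimethylsilyloxy)-3-[(1S)-3-(trimethylsilyloxy)cyclopent-2-en-1-yl]-1-benzofuran-2(3H)-one | C[Si](C)(C)OC1=C[C@H](CC1)[C@@]2(C)C(=O)Oc3ccc(O[Si](C)(C)C)cc23
F3 | step 6 | ring-opened chloromethyl ketone (C8–OH free; 14S,15S,18S,20R; C13 epimers) | ClCC(=O)[C@@]1(C)c2c(O)ccc(O)c2C(O)[C@@H]2[C@@H]1CC[C@]2(C)O
F4 | step 6 | C5-unsubstituted chroman-3-one (14S,15S,18S,20R; C13 epimers) | O=C1COc2ccc(O)c3C(O)[C@@H]4[C@H](CC[C@]4(C)O)[C@]1(C)c23
F5 | step 7 | spiro-ether aldol, the 12,13-dihydro-13-hydroxy derivative of 20 (C12 and C13 epimers) | CC(C)=C[C@H]1O[C@@]23C(=O)C=CC(=O)C2C(O)[C@@H]2[C@H](CC[C@]2(C)O)[C@@]3(C)C1=O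
F6 | step 7 | C13 methanesulfonate of the spiro-ether aldol | CC(C)=C[C@H]1O[C@@]23C(=O)C=CC(=O)C2C(OS(C)(=O)=O)[C@@H]2[C@H](CC[C@]2(C)O)[C@@]3(C)C1=O
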